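**Retrosynthetic overview**
1. Target ⇒ (C17 methylenation, protecting-group removal, acetylation) tetracyclic keto lactone 25; ring D is closed at C16–C13 by 5-exo radical cyclisation of a C8 bromoacetyl group onto a C12=C13 alkene.
2. Ring C comes from C9–C11/C8–C14 (Diels–Alder of buta-1,3-diene with the 2-acetyl unsaturated δ-lactone 20); the lactone ring comes from C9–C10 (Cp2TiCl-mediated epoxide/acrylate coupling at the C10=C20 methylene of ring A) and O–C7 lactonisation.
3. Ring A is made first, by C2–C3 and C4–C5: an enantioselective [4+2] of the silyloxydiene C2=C1(OSi)–C10=C5–C6 with methacrolein C3=C4(C18)–C19, with C20 added in the same flask by Mannich capture at C10 (three components, ten of the twenty skeletal carbons).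
4. Enabling feature: in ring A (C1–C5, C10) the C1 oxygen is 1,4 to the quaternary C4, which carries the C18 methyl and the oxidised C19, and C19 is cis to C6 on the neighbouring C5. This is the para/ortho/endo pattern of a 2-silyloxydiene/α-methylacrolein cycloaddition, with C1 at the ketone level and C19 at the aldehyde level.
5. Ring order: A → lactone → C → D.

Key step: step 3

Remark: atoms carry the ent-kaurane numbers of the target throughout; the "top face" of ring A is the face of C20 (in the target it also carries O1, C19 and C6).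
Assumption: the (R)-configured oxazaborolidinium ion is taken to deliver the (4R,5S) cycloadduct 7; should the sense of induction be the opposite, its (S)-antipode is used.

**Step 1**
Reactants: 1 2-(benzyloxy)acetaldehyde; 2 1-(triphenylphosphoranylidene)propan-2-one
Product: 3 (E)-5-(benzyloxy)pent-3-en-2-one
Conditions: CH2Cl2, 23 °C
Reagents that add atoms: none
Why: Wittig olefination with a stabilised ylide, which should give the (E)-enone selectively.

**Step 2**
Reactants: 3 (E)-5-(benzyloxy)pent-3-en-2-one
Product: 4 (E)-2-(tert-butyldimethylsilyloxy)-5-(benzyloxy)penta-1,3-diene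
Conditions: TBSOTf, Et3N, CH2Cl2, 0 °C
Reagents that add atoms: tert-butyldimethylsilyl triflate CC(C)(C)[Si](C)(C)OS(=O)(=O)C(F)(F)F
Why: soft enolisation of the methyl ketone (silyl triflate/amine) at the α′-methyl group should give the cross-conjugated 2-silyloxydiene with the (E)-alkene untouched.

**Step 3**
Reactants: 4 (E)-2-(tert-butyldimethylsilyloxy)-5-(benzyloxy)penta-1,3-diene; 5 methacrolein; 6 N,N-dimethylmethyleneiminium iodide
Product: 8 ring A keto aldehyde Mannich base (C10–CH2NMe2), via cycloadduct enol silane 7 (not isolated)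
Conditions: (R)-B-(o-tolyl)diphenylprolinol oxazaborolidine·HN(SO2CF3)2 (C24H24BNO·C2HF6NO4S2, 20 mol %), 5 (2 equiv), CH2Cl2, −78 °C; then Et3N (0.3 equiv), 6 (1.5 equiv), −78 → 23 °C; aq. NaHCO3
Reagents that add atoms: none
Why: The protonated oxazaborolidine binds methacrolein and the diene adds in a concerted, asynchronous endo [4+2] cycloaddition (C2–C3 ahead of C4–C5); the enol silane 7 so formed is then captured at C10 by the iminium ion of 6 (Mukaiyama–Mannich) with loss of the silyl group. The closest known reaction types are oxazaborolidinium-catalysed enantioselective Diels–Alder reactions of 2-silyloxy-1,3-dienes with 2-substituted acroleins, and Mannich reactions of silyl enol ethers with preformed iminium salts. Ring A is closed by an intermolecular [4π+2π] cycloaddition, suprafacial on both partners, forming C2–C3 and C4–C5. The quaternary C4 and C5 are set relative to each other by the (E)-diene geometry and the endo position of the formyl group (C19 cis to C6), and in the absolute sense by the catalyst, which shields one face of the bound enal. The step needs regioselectivity (the 2-silyloxy group directs C4 para to C1 and the C5 substituent directs it ortho, so both agree), endo selectivity (formyl rather than methyl endo, as is usual with acyclic dienes) and regiospecific Mannich capture at C10, which is fixed by the position of the enol silane; the C19 aldehyde has no α-hydrogen and is inert to 6.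

**Step 4**
Reactants: 8 ring A keto aldehyde Mannich base
Product: 10 exo-methylene enone aldehyde, via trimethylammonium iodide 9 (not isolated)
Conditions: MeI, CH2Cl2, 23 °C; then aq. NaHCO3, 23 °C; used at once
Reagents that add atoms: none
Why: quaternisation followed by Hofmann-type β-elimination (E1cB through the C1 enolate) should unveil the C10=C20 methylene and erase the C10 stereocentre.

**Step 5**
Reactants: 10 exo-methylene enone aldehyde
Product: 11 allylic diol (O1, C19 and C6 all on the top face)
Conditions: NaBH4, CeCl3·7H2O, MeOH, −78 → −20 °C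
Reagents that add atoms: none
Why: Luche 1,2-reduction of the enone together with reduction of the neopentyl aldehyde; hydride should reach C1 from the bottom face, away from C6 (pushed pseudoaxial by allylic strain with the exocyclic methylene) and C19, placing the new C1 hydroxyl on the top face.

**Step 6**
Reactants: 11 allylic diol
Product: 12 bis(tert-butyldimethylsilyl) ether
Conditions: TBSOTf (2.5 equiv), 2,6-lutidine, CH2Cl2, −78 → 0 °C
Reagents that add atoms: tert-butyldimethylsilyl triflate CC(C)(C)[Si](C)(C)OS(=O)(=O)C(F)(F)F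
Why: silyl triflate silylation protects the hindered secondary allylic and neopentyl primary hydroxyls against the enolate chemistry ahead.

**Step 7**
Reactants: 12 bis(tert-butyldimethylsilyl) ether
Product: 13 C10–C20 spiro epoxide
Conditions: mCPBA, NaHCO3, CH2Cl2, 0 °C
Reagents that add atoms: meta-chloroperoxybenzoic acid OOC(=O)c1cccc(Cl)c1
Why: Prilezhaev epoxidation of the 1,1-disubstituted alkene, expected from the bottom face; the epoxide configuration is immaterial because C10 becomes a planar radical in step 8.

**Step 8**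
Reactants: 13 C10–C20 spiro epoxide; 14 2,2,2-trifluoroethyl acrylate
Product: 16 spirolactone, via hydroxy trifluoroethyl ester 15 (not isolated)
Conditions: Cp2TiCl2 (2.5 equiv), Zn, THF, 23 °C; then 13 and 14 (5 equiv), 23 °C; 1 M HCl work-up
Reagents that add atoms: none
Why: Cp2TiCl (trivalent titanium) opens the epoxide by single-electron transfer to the tertiary C10 radical, which undergoes Giese addition to the acrylate from the bottom face (anti to the axial C19 group and the top-face C1 and C5 substituents), setting C10 with C20 on top and C9 below; reduction of the α-ester radical, protonation and lactonisation of the C20 alkoxide with loss of trifluoroethanol should close the δ-lactone.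

**Step 9**
Reactants: 16 spirolactone
Product: 17 C8-acetyl spirolactone
Conditions: LiN(iPr)2 (2.2 equiv), THF, −78 °C; 1-acetylimidazole, −78 → −40 °C; AcOH quench
Reagents that add atoms: 1-acetylimidazole CC(=O)n1ccnc1
Why: crossed Claisen acylation of the lactone enolate with an acyl imidazole, the second equivalent of base taking up the acidic β-keto lactone; C8 is left as an epimer/enol mixture that step 10 removes.

**Step 10**
Reactants: 17 C8-acetyl spirolactone
Product: 20 acetyl unsaturated lactone, via selenide 18 (not isolated), via selenoxide 19 (not isolated)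
Conditions: PhSeCl, pyridine, CH2Cl2, 0 °C; then 30 % H2O2, 0 → 23 °C; used at once
Reagents that add atoms: none
Why: selenenylation of the β-dicarbonyl followed by selenoxide syn-elimination, which can only involve the C9 hydrogens and so should give the C8=C9 alkene.

**Step 11**
Reactants: 20 acetyl unsaturated lactone; 21 buta-1,3-diene
Product: 22 cis-fused cyclohexene lactone
Conditions: 21 (excess), ZnCl2 (1.0 equiv), CH2Cl2, −20 → 23 °C, sealed tube
Reagents that add atoms: none
Why: Lewis-acid promoted Diels–Alder reaction of a 2-acyl-activated cyclic dienophile; suprafacial addition makes C9–C11 and C8–C14 cis and so sets C8 and C9 relative to each other, while the diene should approach the C8=C9 face on the C1 side, where it meets only the C1 oxygen in the peri position, rather than the C5 side with its CH2OBn branch and the quaternary C4, which sets C8/C9 relative to C10.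

**Step 12**
Reactants: 22 cis-fused cyclohexene lactone
Product: 24 bromomethyl ketone, via trimethylsilyl enol ether 23 (not isolated)
Conditions: LiN(SiMe3)2, Me3SiCl, THF, −78 °C; then NBS, −78 → 0 °C
Reagents that add atoms: N-bromosuccinimide O=C1CCC(=O)N1Br
Why: kinetic enol silane formation at C16, the only enolisable position, followed by electrophilic bromination of the enol silane, which should be faster than any reaction of NBS with the ring alkene.

**Step 13**
Reactants: 24 bromomethyl ketone
Product: 25 tetracyclic keto lactone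
Conditions: Bu3SnH, AIBN (cat.), benzene (0.005 M), 80 °C, slow addition
Reagents that add atoms: none
Why: tin-hydride radical cyclisation in which the C16 α-keto radical adds 5-exo-trig to C13 (expected to be faster than 6-exo closure at C12 through the longer tether) and the C12 radical is reduced; the bridged bicyclo[3.2.1]octane geometry allows only one configuration at C13.

**Step 14**
Reactants: 25 tetracyclic keto lactone
Product: 26 1,19-diol
Conditions: HF·pyridine, THF, 0 → 40 °C
Reagents that add atoms: none
Why: fluoride desilylation removes both silyl ethers under mildly acidic, non-equilibrating conditions while the benzyl ether, lactone and ketone stay intact.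

**Step 15**
Reactants: 26 1,19-diol
Product: 27 1,19-diacetate
Conditions: Ac2O, pyridine, DMAP (cat.), CH2Cl2, 0 → 23 °C
Reagents that add atoms: acetic anhydride CC(=O)OC(C)=O
Why: nucleophile-catalysed acetylation of both hydroxyls, expected to outrun migration of the lactone acyl group from O20 to O1.

**Step 16**
Reactants: 27 1,19-diacetate
Product: 28 6-hydroxy 1,19-diacetate
Conditions: H2 (1 atm), Pd/C, EtOAc, 23 °C
Reagents that add atoms: none
Why: hydrogenolysis of the benzyl ether, placed before the enone is made so that no alkene is exposed to hydrogen.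

**Step 17**
Reactants: 28 6-hydroxy 1,19-diacetate
Product: 30 target CNP0105570.2, via anilinomethyl ketone 29 (not isolated)
Conditions: (CH2O)n, PhNHMe·CF3CO2H, THF, 65 °C
Reagents that add atoms: paraformaldehyde (formaldehyde) C=O
Why: Mannich-type α-methylenation (aminomethylation, then elimination of N-methylaniline) at C16, the only enolisable position of the C15 ketone, under mildly acidic conditions that acetates, lactone and the free primary alcohol should tolerate.

**Compound list**
1 | 2-(benzyloxy)acetaldehyde | O=CCOCc1ccccc1 | starting material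
2 | 1-(triphenylphosphoranylidene)propan-2-one | CC(=O)C=P(c1ccccc1)(c1ccccc1)c1ccccc1 | starting material
3 | (E)-5-(benzyloxy)pent-3-en-2-one | CC(=O)/C=C/COCc1ccccc1 | intermediate
4 | (E)-2-(tert-butyldimethylsilyloxy)-5-(benzyloxy)penta-1,3-diene | C=C(O[Si](C)(C)C(C)(C)C)/C=C/COCc1ccccc1 | intermediate
5 | 2-methylprop-2-enal (methacrolein) | CC(=C)C=O | starting material
6 | N,N-dimethylmethyleneiminium iodide (Eschenmoser's salt) | C=[N+](C)C.[I-] | starting material
7 | (1R,2S)-2-[(benzyloxy)methyl]-4-[(tert-butyldimethylsilyl)oxy]-1-methylcyclohex-3-ene-1-carbaldehyde (formyl C19 cis to C6) | C1=C(O[Si](C)(C)C(C)(C)C)CC[C@@](C)(C=O)[C@H]1COCc2ccccc2 | intermediate (not isolated)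
8 | 2-[(benzyloxy)methyl]-3-[(dimethylamino)methyl]-1-methyl-4-oxocyclohexane-1-carbaldehyde (C19 cis to C6; aminomethyl at C10 trans to C6, C10 epimer immaterial) | [C@@H]1(CN(C)C)C(=O)CC[C@@](C)(C=O)[C@H]1COCc2ccccc2 | intermediate
9 | N-methyl quaternary ammonium iodide of 8 | [C@@H]1(C[N+](C)(C)C)C(=O)CC[C@@](C)(C=O)[C@H]1COCc2ccccc2.[I-] | intermediate (not isolated)
10 | 2-[(benzyloxy)methyl]-1-methyl-3-methylidene-4-oxocyclohexane-1-carbaldehyde (C19 cis to C6) | C=C1C(=O)CC[C@@](C)(C=O)[C@H]1COCc2ccccc2 | intermediate
11 | 3-[(benzyloxy)methyl]-4-(hydroxymethyl)-4-methyl-2-methylidenecyclohexan-1-ol (O1, C19, C6 all on the top face) | C=C1[C@@H](O)CC[C@@](C)(CO)[C@H]1COCc2ccccc2 | intermediate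
12 | bis(tert-butyldimethylsilyl) ether of 11 | C=C1[C@@H](O[Si](C)(C)C(C)(C)C)CC[C@@](C)(CO[Si](C)(C)C(C)(C)C)[C@H]1COCc2ccccc2 | intermediate
13 | C10–C20 spiro epoxide of 12 (1-oxaspiro[2.5]octane, oxygen on the bottom face; the C10 epimer converges) | C1O[C@@]12[C@@H](O[Si](C)(C)C(C)(C)C)CC[C@@](C)(CO[Si](C)(C)C(C)(C)C)[C@H]2COCc3ccccc3 | intermediate
14 | 2,2,2-trifluoroethyl prop-2-enoate | C=CC(=O)OCC(F)(F)F | starting material
15 | 2,2,2-trifluoroethyl 3-[ring A C10]propanoate bearing C10–CH2OH (C20 top, C9 bottom) | O=C(OCC(F)(F)F)CC[C@]1(CO)[C@@H](O[Si](C)(C)C(C)(C)C)CC[C@@](C)(CO[Si](C)(C)C(C)(C)C)[C@H]1COCc2ccccc2 | intermediate (not isolated)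
16 | spirolactone (2-oxaspiro[5.5]undecan-3-one; ring A spiro at C10 to the C7 δ-lactone, C20 top, C9 bottom) | O=C1CC[C@]2(CO1)[C@@H](O[Si](C)(C)C(C)(C)C)CC[C@@](C)(CO[Si](C)(C)C(C)(C)C)[C@H]2COCc3ccccc3 | intermediate
17 | C8-acetyl spirolactone (β-keto lactone, C8 epimers/enol) | CC(=O)C1C[C@]2(COC1=O)[C@@H](O[Si](C)(C)C(C)(C)C)CC[C@@](C)(CO[Si](C)(C)C(C)(C)C)[C@H]2COCc3ccccc3 | intermediate
18 | C8-phenylselanyl derivative of 17 | CC(=O)C1([Se]c4ccccc4)C[C@]2(COC1=O)[C@@H](O[Si](C)(C)C(C)(C)C)CC[C@@](C)(CO[Si](C)(C)C(C)(C)C)[C@H]2COCc3ccccc3 | intermediate (not isolated)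
19 | selenoxide of 18 | CC(=O)C1([Se](=O)c4ccccc4)C[C@]2(COC1=O)[C@@H](O[Si](C)(C)C(C)(C)C)CC[C@@](C)(CO[Si](C)(C)C(C)(C)C)[C@H]2COCc3ccccc3 | intermediate (not isolated)
20 | 4-acetyl-2-oxaspiro[5.5]undec-4-en-3-one derivative (C8=C9 alkene, C8 acetyl) | CC(=O)C1=C[C@]2(COC1=O)[C@@H](O[Si](C)(C)C(C)(C)C)CC[C@@](C)(CO[Si](C)(C)C(C)(C)C)[C@H]2COCc3ccccc3 | intermediate
21 | buta-1,3-diene | C=CC=C | starting material
22 | cycloadduct: lactone cis-fused to ring C cyclohexene (C12=C13), C8 acetyl; C11 and C14 on the C1 side of the lactone ring, H9 and C15 on the C5 side | CC(=O)[C@]12CC=CC[C@H]1[C@]3(COC2=O)[C@@H](O[Si](C)(C)C(C)(C)C)CC[C@@](C)(CO[Si](C)(C)C(C)(C)C)[C@H]3COCc4ccccc4 | intermediate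
23 | trimethylsilyl enol ether of 22 (C15(OSiMe3)=C16H2) | C=C(O[Si](C)(C)C)[C@]12CC=CC[C@H]1[C@]3(COC2=O)[C@@H](O[Si](C)(C)C(C)(C)C)CC[C@@](C)(CO[Si](C)(C)C(C)(C)C)[C@H]3COCc4ccccc4 | intermediate (not isolated)
24 | C8 bromoacetyl analogue of 22 | BrCC(=O)[C@]12CC=CC[C@H]1[C@]3(COC2=O)[C@@H](O[Si](C)(C)C(C)(C)C)CC[C@@](C)(CO[Si](C)(C)C(C)(C)C)[C@H]3COCc4ccccc4 | intermediate
25 | 17-nor tetracyclic keto lactone (7,20-lactone, bicyclo[3.2.1]octan-15-one), 1,19-bis-TBS ether, 6-benzyl ether | C1C(=O)[C@]23C[C@H]1CC[C@H]2[C@]1(COC3=O)[C@@H](O[Si](C)(C)C(C)(C)C)CC[C@@](C)(CO[Si](C)(C)C(C)(C)C)[C@H]1COCc2ccccc2 | intermediate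
26 | 1,19-diol of 25 | C1C(=O)[C@]23C[C@H]1CC[C@H]2[C@]1(COC3=O)[C@@H](O)CC[C@@](C)(CO)[C@H]1COCc2ccccc2 | intermediate
27 | 1,19-diacetate, 6-benzyl ether | C1C(=O)[C@]23C[C@H]1CC[C@H]2[C@]1(COC3=O)[C@@H](OC(C)=O)CC[C@@](C)(COC(C)=O)[C@H]1COCc2ccccc2 | intermediate
28 | 6-hydroxy 1,19-diacetate (17-nor target) | C1C(=O)[C@]23C[C@H]1CC[C@H]2[C@]1(COC3=O)[C@@H](OC(C)=O)CC[C@@](C)(COC(C)=O)[C@H]1CO | intermediate
29 | 16-[(N-methylanilino)methyl] ketone (C16 epimers) | CN(CC1C(=O)[C@]23C[C@H]1CC[C@H]2[C@]1(COC3=O)[C@@H](OC(C)=O)CC[C@@](C)(COC(C)=O)[C@H]1CO)c1ccccc1 | intermediate (not isolated)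
30 | CNP0105570.2 | C=C1C(=O)[C@]23C[C@H]1CC[C@H]2[C@]1(COC3=O)[C@@H](OC(C)=O)CC[C@@](C)(COC(C)=O)[C@H]1CO | target

**Totals and risks**
Total step count: 17. Longest linear sequence: 17 steps (1 → 30).

Three steps most likely to fail:

1. Step 11. What may go wrong: sluggish cycloaddition at the neopentyl-type C9, and approach of the diene to the C5 face of the lactone (loss of facial selectivity). The fallback replaces the intermolecular cycloaddition by intramolecular delivery of the diene from the C1 oxygen; it sets out from 20 and comes back at 22. HF·pyridine frees both hydroxyls of 20 to give the diol dienophile F1. Chlorodimethyl(buta-1,3-dien-2-yl)silane F2, made from the Grignard reagent of 2-chloro-1,3-butadiene and Me2SiCl2, with imidazole gives the bis(dienylsilyl) ether F3. Heating in toluene at 110 °C should effect a type 2 intramolecular Diels–Alder reaction; the diene tethered to O1 can reach C9/C8 only from the C1 face, giving the bridged siloxane cycloadduct F4, while the C19 silyl ether cannot reach the dienophile. Buffered Bu4NF/AcOH cleaves both silicon groups, with protodesilylation of the C12 vinylsilane, to give the diol cycloadduct F5. TBSOTf/2,6-lutidine then returns 22.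

2. Step 13. What may go wrong: hydrogen-atom transfer to the α-keto radical before it cyclises (simple debromination), or 6-exo closure at C12. The fallback closes ring D by organopalladium rather than radical chemistry; it sets out from 22 and comes back at 25. The enol silane 23 is made as in step 12 and isolated. Stoichiometric Pd(OAc)2 (divalent palladium) in MeCN at 23 °C should effect oxidative cycloalkenylation (Saegusa–Ito-type enolate palladation, 5-exo carbopalladation of C12=C13, β-hydride elimination towards C11) to give the C11=C12 alkene F6. Hydrogenation with H2 and RhCl(PPh3)3, which leaves the benzyl ether, gives 25.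

3. Step 3. What may go wrong: loss of the enol silane before the iminium ion captures it (protodesilylation by the acidic catalyst, or Mukaiyama–Michael consumption by excess methacrolein), with loss of regiocontrol at C10. The fallback keeps the cycloaddition but introduces C20 by aldol chemistry in separate flasks; it sets out from 4 and 5 and comes back at 10. The cycloaddition is run alone and 7 is isolated. A Mukaiyama aldol reaction with aqueous formaldehyde and Sc(OTf)3 in THF gives the β-hydroxy ketone F7, regiospecifically at C10. MsCl/Et3N then converts F7 through the mesylate F8 into 10 by β-elimination.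

**Further compounds**
F1 | step 11 | diol dienophile (20 without the two silyl groups) | CC(=O)C1=C[C@]2(COC1=O)[C@@H](O)CC[C@@](C)(CO)[C@H]2COCc3ccccc3
F2 | step 11 | chlorodimethyl(buta-1,3-dien-2-yl)silane | C=CC(=C)[Si](C)(C)Cl
F3 | step 11 | bis[(buta-1,3-dien-2-yl)dimethylsilyl] ether of F1 | CC(=O)C1=C[C@]2(COC1=O)[C@@H](O[Si](C)(C)C(=C)C=C)CC[C@@](C)(CO[Si](C)(C)C(=C)C=C)[C@H]2COCc3ccccc3
F4 | step 11 | bridged siloxane cycloadduct (C12–SiMe2–O1 tether, C12=C13 alkene; C19 dienylsilyl ether intact) | CC(=O)[C@]12CC=C4C[C@H]1[C@]3(COC2=O)[C@@H](O[Si]4(C)C)CC[C@@](C)(CO[Si](C)(C)C(=C)C=C)[C@H]3COCc5ccccc5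
F5 | step 11 | diol cycloadduct (22 without the two silyl groups) | CC(=O)[C@]12CC=CC[C@H]1[C@]3(COC2=O)[C@@H](O)CC[C@@](C)(CO)[C@H]3COCc4ccccc4
F6 | step 13 | 11,12-didehydro analogue of 25 | C1C(=O)[C@]23C[C@H]1C=C[C@H]2[C@]1(COC3=O)[C@@H](O[Si](C)(C)C(C)(C)C)CC[C@@](C)(CO[Si](C)(C)C(C)(C)C)[C@H]1COCc2ccccc2
F7 | step 3 | 2-[(benzyloxy)methyl]-3-(hydroxymethyl)-1-methyl-4-oxocyclohexane-1-carbaldehyde (C10 epimer immaterial) | [C@@H]1(CO)C(=O)CC[C@@](C)(C=O)[C@H]1COCc2ccccc2
F8 | step 3 | methanesulfonate of F7 | [C@@H]1(COS(C)(=O)=O)C(=O)CC[C@@](C)(C=O)[C@H]1COCc2ccccc2
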